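## Retrosynthetic overview

1. Kushenol U ⇐ O1–C2 bond: catalyst-controlled intramolecular oxa-Michael addition of a 2'-hydroxychalcone sets C-2 as S; ring C is the only ring made and is made last, with MOM removal in the same flask.
2. Chalcone ⇐ Claisen–Schmidt condensation of a ring A 2'-hydroxyacetophenone with 4-(methoxymethoxy)benzaldehyde (ring B bought).
3. Ring A acetophenone ⇐ 5-methoxyresorcinol bis-MOM ether by two directed ortho-metalations: C-alkylation with (S)-lavandulyl iodide between the OMOM groups, then acetylation between OMOM and OMe with selective release of the 2'-OH.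
4. (S)-Lavandulyl iodide ⇐ Evans deconjugative α-prenylation of an N-(3-methylbut-2-enoyl)oxazolidinone (sets the side-chain centre), then reduction and iodination.

## Assumptions

- "Lav" means the target side chain (2R)-5-methyl-2-(prop-1-en-2-yl)hex-4-en-1-yl. It derives from (S)-lavandulol; the descriptor changes from S to R on attachment to the arene only because the CIP priorities change.
- 4-(Methoxymethoxy)benzaldehyde, N-methoxy-N-methylacetamide and the oxazolidinone are taken as catalogue compounds.
- Catalyst A is 1-[3,5-bis(trifluoromethyl)phenyl]-3-(3,3-dimethyl-1-{[tris(4-methoxyphenyl)-λ5-phosphanylidene]amino}butan-2-yl)thiourea, SMILES (stereochemistry not shown) COc1ccc(cc1)P(=NCC(NC(=S)Nc1cc(cc(c1)C(F)(F)F)C(F)(F)F)C(C)(C)C)(c1ccc(OC)cc1)c1ccc(OC)cc1. It is made beforehand from the azido-thiourea and tris(4-methoxyphenyl)phosphine and is not counted as a route step.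
- The sense of induction of catalyst A is not predictable in advance. It is to be established in a test run; either enantiomer of the catalyst can be made from the corresponding tert-leucine.

## Route

Step 1
Reactants: 1 (4S)-4-benzyl-1,3-oxazolidin-2-one; 2 3-methylbut-2-enoyl chloride
Product: 4 (4S)-4-benzyl-3-(3-methylbut-2-enoyl)-1,3-oxazolidin-2-one, via N-lithio oxazolidinone 3 (not isolated)
Conditions: n-BuLi, THF, −78 °C; then 2, −78 → 0 °C
Reagents that add atoms: none
Why: N-acylation of a lithiated Evans oxazolidinone with an acid chloride (imide formation) is fast at −78 °C and leaves the auxiliary centre untouched; no new stereocentre.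

Step 2
Reactants: 4 (4S)-4-benzyl-3-(3-methylbut-2-enoyl)-1,3-oxazolidin-2-one; 5 1-bromo-3-methylbut-2-ene (prenyl bromide)
Product: 7 (4S)-4-benzyl-3-[(2S)-5-methyl-2-(prop-1-en-2-yl)hex-4-enoyl]-1,3-oxazolidin-2-one, via sodium dienolate 6 (not isolated)
Conditions: NaN(SiMe3)2, THF, −78 °C; then 5, −78 → −30 °C
Reagents that add atoms: none
Why: Evans asymmetric alkylation in its deconjugative variant: γ-deprotonation gives the sodium-chelated Z-dienolate, which is alkylated at C-α on the face opposite the benzyl group, so the new centre is S and the double bond moves out of conjugation to become the isopropenyl group (minor diastereomer removed by chromatography).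

Step 3
Reactants: 7 (4S)-4-benzyl-3-[(2S)-5-methyl-2-(prop-1-en-2-yl)hex-4-enoyl]-1,3-oxazolidin-2-one
Product: 8 (2S)-5-methyl-2-(prop-1-en-2-yl)hex-4-en-1-ol [(S)-lavandulol]
Conditions: LiBH4, MeOH (1 equiv), Et2O, 0 °C
Reagents that add atoms: none
Why: Reductive cleavage of the N-acyl oxazolidinone with LiBH4 (hydride reduction of the exocyclic imide carbonyl) gives the primary alcohol under non-basic conditions, so the allylic α-centre is not epimerised and the auxiliary is recovered.

Step 4
Reactants: 8 (S)-lavandulol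
Product: 9 (3S)-3-(iodomethyl)-2,6-dimethylhepta-1,5-diene [(S)-lavandulyl iodide]
Conditions: I2, PPh3, imidazole, CH2Cl2, 0 °C → rt
Reagents that add atoms: iodine, II
Why: Appel-type iodination of the unhindered primary alcohol is a substitution at CH2, one carbon away from the stereocentre, which is therefore untouched.

Step 5
Reactants: 10 5-methoxybenzene-1,3-diol (5-methoxyresorcinol)
Product: 11 1-methoxy-3,5-bis(methoxymethoxy)benzene
Conditions: NaH, DMF, 0 °C; MOMCl, 0 °C → rt
Reagents that add atoms: chloromethyl methyl ether, COCCl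
Why: Williamson ether synthesis on both phenoxides; the two OMOM groups later direct the ortho-lithiations and are stable to every basic step.

Step 6
Reactants: 11 1-methoxy-3,5-bis(methoxymethoxy)benzene; 9 (S)-lavandulyl iodide
Product: 14 5-methoxy-1,3-bis(methoxymethoxy)-2-Lav-benzene, via aryllithium 12 (not isolated), via arylmagnesium bromide 13 (not isolated)
Conditions: 11 (1.5 equiv), n-BuLi, THF, 0 °C; MgBr2·OEt2; then 9, Li2CuCl4 (5 mol %), THF/NMP, 0 °C → rt
Reagents that add atoms: none
Why: Directed ortho-metalation places lithium between the two OMOM groups, transmetalation to magnesium lowers basicity (suppressing E2 at the allylic β-hydrogen of 9), and the Kochi-type copper-catalysed Grignard–alkyl iodide coupling forms the aryl–CH2 bond without touching the stereocentre.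

Step 7
Reactants: 14 5-methoxy-1,3-bis(methoxymethoxy)-2-Lav-benzene; 15 N-methoxy-N-methylacetamide
Product: 18 1-[2-hydroxy-6-methoxy-4-(methoxymethoxy)-3-Lav-phenyl]ethan-1-one, via aryllithium 16 (not isolated), via bis-MOM ketone 17 (not isolated)
Conditions: n-BuLi, THF, 0 °C; 15, −78 → 0 °C; then 1 M HCl in MeOH, 0 °C → rt (TLC control); NaHCO3
Reagents that add atoms: none
Why: The only ring C–H sites left (equivalent, each between OMOM and OMe) undergo directed ortho-metalation, the aryllithium gives the methyl ketone by Weinreb ketone synthesis, and on acidification the MOM group flanked by acetyl and Lav is cleaved selectively (chelation-assisted acetal exchange driven by the O–H···O=C hydrogen bond) while the 4-OMOM group, deactivated by conjugation with the para carbonyl, survives.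

Step 8
Reactants: 18 1-[2-hydroxy-6-methoxy-4-(methoxymethoxy)-3-Lav-phenyl]ethan-1-one; 19 4-(methoxymethoxy)benzaldehyde
Product: 20 (2E)-1-[2-hydroxy-6-methoxy-4-(methoxymethoxy)-3-Lav-phenyl]-3-[4-(methoxymethoxy)phenyl]prop-2-en-1-one
Conditions: KOH (50% aq.), EtOH, rt, 36 h; then cold 1 M HCl to pH 5–6
Reagents that add atoms: none
Why: Claisen–Schmidt aldol condensation of the acetophenone enolate with the non-enolisable aldehyde, then E1cB dehydration, gives the E-enone under thermodynamic control; MOM ethers and the side-chain centre are inert to hydroxide, and in strong base the product rests as the open chalcone phenoxide.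

Step 9
Reactants: 20 (2E)-1-[2-hydroxy-6-methoxy-4-(methoxymethoxy)-3-Lav-phenyl]-3-[4-(methoxymethoxy)phenyl]prop-2-en-1-one
Product: 22 kushenol U [(2S)-7-hydroxy-2-(4-hydroxyphenyl)-5-methoxy-8-Lav-2,3-dihydro-4H-chromen-4-one], via bis-MOM flavanone 21 (not isolated)
Conditions: catalyst A (10 mol %, enantiomer chosen for the 2S configuration of 21), toluene, −20 °C, 48 h; then 3 M HCl in MeOH, rt, 12 h
Reagents that add atoms: none
Why: Proposed new method: the strongly basic iminophosphorane of catalyst A deprotonates the single free (chelated) phenol of 20 to a tight aminophosphonium phenoxide ion pair in which the thiourea N–H bonds hold the ketone oxygen, the enone is fixed s-cis in the chiral pocket and the phenoxide oxygen adds 6-endo to the Si face of C-β (oxa-Michael ring closure forming O1–C2 and setting C-2 as S under catalyst control, the side-chain centre being five bonds away), after which the enolate is protonated by the next molecule of the more acidic 20 so that no free base is left to reopen the ring before methanolic HCl is added, which quenches the catalyst and removes both MOM groups by acetal exchange without epimerising C-2; the closest known reaction types are the cinchona-thiourea-catalysed oxa-Michael cyclisation of activated alkylidene β-ketoester chalcones and bifunctional iminophosphorane-catalysed intramolecular oxa-Michael additions of alcohols to α,β-unsaturated esters, neither shown on an unactivated 2'-hydroxychalcone.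

The two C-2 epimers are diastereomers; any residual 2R epimer is removed from 22 by recrystallisation or preparative HPLC.

## Compound list

1 | (4S)-4-benzyl-1,3-oxazolidin-2-one | O=C1N[C@@H](Cc2ccccc2)CO1 | starting material
2 | 3-methylbut-2-enoyl chloride | CC(C)=CC(=O)Cl | starting material
3 | (4S)-4-benzyl-3-lithio-1,3-oxazolidin-2-one | [Li]N1[C@@H](Cc2ccccc2)COC1=O | intermediate
4 | (4S)-4-benzyl-3-(3-methylbut-2-enoyl)-1,3-oxazolidin-2-one | CC(C)=CC(=O)N1[C@@H](Cc2ccccc2)COC1=O | intermediate
5 | 1-bromo-3-methylbut-2-ene | CC(C)=CCBr | starting material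
6 | sodium (1Z)-1-[(4S)-4-benzyl-2-oxo-1,3-oxazolidin-3-yl]-3-methylbuta-1,3-dien-1-olate | C=C(C)/C=C(\O[Na])N1[C@@H](Cc2ccccc2)COC1=O | intermediate
7 | (4S)-4-benzyl-3-[(2S)-5-methyl-2-(prop-1-en-2-yl)hex-4-enoyl]-1,3-oxazolidin-2-one | C=C(C)[C@H](CC=C(C)C)C(=O)N1[C@@H](Cc2ccccc2)COC1=O | intermediate
8 | (2S)-5-methyl-2-(prop-1-en-2-yl)hex-4-en-1-ol | C=C(C)[C@H](CC=C(C)C)CO | intermediate
9 | (3S)-3-(iodomethyl)-2,6-dimethylhepta-1,5-diene | C=C(C)[C@H](CC=C(C)C)CI | intermediate
10 | 5-methoxybenzene-1,3-diol | COc1cc(O)cc(O)c1 | starting material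
11 | 1-methoxy-3,5-bis(methoxymethoxy)benzene | COCOc1cc(OC)cc(OCOC)c1 | intermediate
12 | [4-methoxy-2,6-bis(methoxymethoxy)phenyl]lithium | [Li]c1c(OCOC)cc(OC)cc1OCOC | intermediate
13 | [4-methoxy-2,6-bis(methoxymethoxy)phenyl]magnesium bromide | Br[Mg]c1c(OCOC)cc(OC)cc1OCOC | intermediate
14 | 5-methoxy-1,3-bis(methoxymethoxy)-2-[(2R)-5-methyl-2-(prop-1-en-2-yl)hex-4-en-1-yl]benzene | C=C(C)[C@H](CC=C(C)C)Cc1c(OCOC)cc(OC)cc1OCOC | intermediate
15 | N-methoxy-N-methylacetamide | CC(=O)N(C)OC | starting material
16 | {6-methoxy-2,4-bis(methoxymethoxy)-3-[(2R)-5-methyl-2-(prop-1-en-2-yl)hex-4-en-1-yl]phenyl}lithium | C=C(C)[C@H](CC=C(C)C)Cc1c(OCOC)cc(OC)c([Li])c1OCOC | intermediate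
17 | 1-{6-methoxy-2,4-bis(methoxymethoxy)-3-[(2R)-5-methyl-2-(prop-1-en-2-yl)hex-4-en-1-yl]phenyl}ethan-1-one | C=C(C)[C@H](CC=C(C)C)Cc1c(OCOC)cc(OC)c(C(C)=O)c1OCOC | intermediate
18 | 1-{2-hydroxy-6-methoxy-4-(methoxymethoxy)-3-[(2R)-5-methyl-2-(prop-1-en-2-yl)hex-4-en-1-yl]phenyl}ethan-1-one | C=C(C)[C@H](CC=C(C)C)Cc1c(OCOC)cc(OC)c(C(C)=O)c1O | intermediate
19 | 4-(methoxymethoxy)benzaldehyde | COCOc1ccc(C=O)cc1 | starting material
20 | (2E)-1-{2-hydroxy-6-methoxy-4-(methoxymethoxy)-3-[(2R)-5-methyl-2-(prop-1-en-2-yl)hex-4-en-1-yl]phenyl}-3-[4-(methoxymethoxy)phenyl]prop-2-en-1-one | C=C(C)[C@H](CC=C(C)C)Cc1c(OCOC)cc(OC)c(C(=O)/C=C/c2ccc(OCOC)cc2)c1O | intermediate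
21 | (2S)-5-methoxy-7-(methoxymethoxy)-2-[4-(methoxymethoxy)phenyl]-8-[(2R)-5-methyl-2-(prop-1-en-2-yl)hex-4-en-1-yl]-2,3-dihydro-4H-chromen-4-one | C=C(C)[C@H](CC=C(C)C)Cc1c(OCOC)cc(OC)c2c1O[C@H](c1ccc(OCOC)cc1)CC2=O | intermediate
22 | kushenol U, (2S)-7-hydroxy-2-(4-hydroxyphenyl)-5-methoxy-8-[(2R)-5-methyl-2-(prop-1-en-2-yl)hex-4-en-1-yl]-2,3-dihydro-4H-chromen-4-one | C=C(C)[C@H](CC=C(C)C)Cc1c(O)cc(OC)c2c1O[C@H](c1ccc(O)cc1)CC2=O | target

## Step count and risks

Total step count: 9 (steps 7 and 9 each run two stages in one flask).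
Longest linear sequence: 8 steps (1 → 2 → 3 → 4 → 6 → 7 → 8 → 9).

The three steps most likely to fail:

**Step 9 (proposed new cyclisation).** Turnover may be poor with the hindered phenoxide, or the two C-2 epimers may form with low selectivity. The fallback uses known chemistry, sets out from 18 and comes back at 21. Compound 18 is heated with N,N-dimethylformamide dimethyl acetal (toluene, 100 °C) to give the enaminone (2E)-3-(dimethylamino)-1-[2-hydroxy-6-methoxy-4-(methoxymethoxy)-3-Lav-phenyl]prop-2-en-1-one F4. This is closed with loss of dimethylamine (silica gel or brief dilute aqueous HCl in CH2Cl2, rt) to the chromone 5-methoxy-7-(methoxymethoxy)-8-Lav-4H-chromen-4-one F5. Rhodium-catalysed asymmetric conjugate addition of commercial [4-(methoxymethoxy)phenyl]boronic acid to F5 ([Rh(OH)(C8H12)]2, an electron-poor MeO-BIPHEP-type bisphosphine of the handedness that gives 2S, toluene/H2O, rt) gives 21. Here C-2 is set by C–C bond formation. Compound 21 is then deprotected with 3 M HCl in MeOH as in the second stage of step 9.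

**Step 6 (copper-catalysed aryl–alkyl coupling).** The β-branched iodide may react slowly or eliminate to the diene. The fallback sets out from 11 and 9 and comes back at 14. Aryllithium 12, made from 11 as before, is quenched with iodine to give 2-iodo-5-methoxy-1,3-bis(methoxymethoxy)benzene F1. Iodide 9 is converted with Zn dust and LiCl in THF (40 °C) into [(2S)-5-methyl-2-(prop-1-en-2-yl)hex-4-en-1-yl]zinc iodide F2. Negishi cross-coupling of F1 and F2 (Pd(OAc)2, SPhos, THF, 50 °C) gives 14. The organozinc is far less basic than the Grignard reagent, and the stereocentre is β to zinc and not involved.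

**Step 7 (acetylation with selective cleavage of one MOM group in the same flask).** The acid stage may also cleave the 4-OMOM group or stop short. The fallback sets out from 17 and comes back at 18. Compound 17 is isolated after a neutral NH4Cl work-up, and both MOM groups are removed (3 M HCl in MeOH, rt) to give 1-[2,4-dihydroxy-6-methoxy-3-Lav-phenyl]ethan-1-one F3. The 4-OH is then re-protected selectively (MOMCl, K2CO3, acetone, rt) to give 18; the 2-OH is hydrogen-bonded to the ketone and flanked by two substituents, so it does not react.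

## Further compounds

F1 | step 6 | 2-iodo-5-methoxy-1,3-bis(methoxymethoxy)benzene | COCOc1cc(OC)cc(OCOC)c1I
F2 | step 6 | [(2S)-5-methyl-2-(prop-1-en-2-yl)hex-4-en-1-yl]zinc iodide | C=C(C)[C@H](CC=C(C)C)C[Zn]I
F3 | step 7 | 1-{2,4-dihydroxy-6-methoxy-3-[(2R)-5-methyl-2-(prop-1-en-2-yl)hex-4-en-1-yl]phenyl}ethan-1-one | C=C(C)[C@H](CC=C(C)C)Cc1c(O)cc(OC)c(C(C)=O)c1O
F4 | step 9 | (2E)-3-(dimethylamino)-1-{2-hydroxy-6-methoxy-4-(methoxymethoxy)-3-[(2R)-5-methyl-2-(prop-1-en-2-yl)hex-4-en-1-yl]phenyl}prop-2-en-1-one | C=C(C)[C@H](CC=C(C)C)Cc1c(OCOC)cc(OC)c(C(=O)/C=C/N(C)C)c1O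
F5 | step 9 | 5-methoxy-7-(methoxymethoxy)-8-[(2R)-5-methyl-2-(prop-1-en-2-yl)hex-4-en-1-yl]-4H-chromen-4-one | C=C(C)[C@H](CC=C(C)C)Cc1c(OCOC)cc(OC)c2c1OC=CC2=O
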